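## Retrosynthetic overview
1. The target ⇒ aryl acetate 22 ⇒ transannular bromonium/alkene cyclisation of the 19-membered macrolide diene 21. This forms C2–C7 and C6–Br, so the cyclohexene is the last ring made.
2. 21 ⇒ C10 ketone 19, through chelate-controlled reduction and SN2 inversion to the bromide. 19 ⇒ seco acid 17 by macrolactonisation at O-14.
3. Seco acid ⇒ oxane ketal 7 + allylic alcohol 12, joined in one pot by two [3,3] shifts. The ketal Claisen makes C8–C9 and the E-C6=C7 bond; the aromatic Claisen makes Ar–C1 and C2=C3.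
4. Both 7 and 12 come from (R)-linalool, which supplies all 20 terpene carbons. C11 is bought, and C14 is set by reduction of a conformationally locked oxanone.
5. Ring order: oxane, then macrolactone, then bromocyclohexene.

Assumption: (R)-(−)-linalool of high ee and tert-butyl 4-fluorobenzoate are bought. Late intermediates carry the diterpene locants C1 (ArCH2) to C15 (OCMe2); the target is 6S,7S,10R,11R,14S.

## Route

Step 1
Reactants: 1 (R)-(−)-linalool
Product: 3 (3RS,6R)-2,2,6-trimethyl-6-vinyloxan-3-ol (pyranoid linalool oxide), via 6,7-epoxylinalool 2 (not isolated)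
Conditions: mCPBA, CH2Cl2, 0 °C; then PTSA (cat.), 0 °C to rt; pyranoid fraction (about 20 %, about 1:1 at C3) separated from the furanoid oxides
Reagents that add atoms: mCPBA, OOC(=O)c1cccc(Cl)c1
Why: Prilezhaev epoxidation takes only the trisubstituted alkene, and acid-catalysed 6-endo opening at the tertiary carbon closes the oxane; C6 (= C11) is bought and untouched, and C3 (= C14) is unselective here and is reset in steps 4–5.

Step 2
Reactants: 3 (3RS,6R)-2,2,6-trimethyl-6-vinyloxan-3-ol
Product: 4 1-[(2R,5RS)-5-hydroxy-2,6,6-trimethyloxan-2-yl]ethan-1-one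
Conditions: PdCl2 (10 mol %), CuCl (co-catalyst), O2, DMF/H2O 7:1, rt to 40 °C
Reagents that add atoms: water, O
Why: Tsuji–Wacker oxidation, in which Markovnikov hydroxypalladation of the only alkene gives the methyl ketone (C10=O, C9H3) without touching the quaternary centre.

Step 3
Reactants: 4 1-[(2R,5RS)-5-hydroxy-2,6,6-trimethyloxan-2-yl]ethan-1-one
Product: 5 (3RS,6R)-6-(1,1-dimethoxyethyl)-2,2,6-trimethyloxan-3-ol
Conditions: HC(OMe)3, MeOH, PPTS (cat.), rt; Et3N quench
Reagents that add atoms: trimethyl orthoformate, COC(OC)OC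
Why: Acid-catalysed ketalisation driven by the orthoformate works for α-alkoxy methyl ketones next to a fully substituted carbon, and the bridged internal ketal of the cis epimer would need a boat oxane, so it does not compete in MeOH.

Step 4
Reactants: 5 (3RS,6R)-6-(1,1-dimethoxyethyl)-2,2,6-trimethyloxan-3-ol
Product: 6 (6R)-6-(1,1-dimethoxyethyl)-2,2,6-trimethyloxan-3-one
Conditions: TPAP (5 mol %), NMO, 4 Å MS, CH2Cl2, rt
Reagents that add atoms: none
Why: Ley–Griffith oxidation under neutral conditions spares the ketal and merges both C3 epimers into one ketone.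

Step 5
Reactants: 6 (6R)-6-(1,1-dimethoxyethyl)-2,2,6-trimethyloxan-3-one
Product: 7 (3S,6R)-6-(1,1-dimethoxyethyl)-2,2,6-trimethyloxan-3-ol
Conditions: NaBH4, MeOH, −20 °C
Reagents that add atoms: none
Why: In this substrate-controlled hydride reduction the tert-alkyl-like ketal group sits equatorial and locks the chair with 6-CH3 axial, so hydride adds axially, anti to the axial 2-CH3, and gives the equatorial 3-OH cis to 6-CH3 (= 14S set by 11R).

Step 6
Reactants: 1 (R)-(−)-linalool; 8 tert-butyl 4-fluorobenzoate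
Product: 10 4-{[(3R)-3,7-dimethylocta-1,6-dien-3-yl]oxy}benzoic acid, via tert-butyl 4-(linalyloxy)benzoate 9 (not isolated)
Conditions: KHMDS, THF, 0 °C, then 8, rt to 50 °C; then powdered KOH, THF, rt; 1 M HCl to pH 4, 0 °C
Reagents that add atoms: potassium hydroxide, [K+].[OH-]
Why: SNAr of the tertiary potassium alkoxide on the para-activated fluoride proceeds because the tert-butyl ester blocks transesterification and the carbinol C–O bond is not touched, and BAc2 cleavage of the tert-butyl benzoate follows in the same pot.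

Step 7
Reactants: 10 4-{[(3R)-3,7-dimethylocta-1,6-dien-3-yl]oxy}benzoic acid
Product: 12 4-{[(3R,6RS)-6-hydroxy-3,7-dimethylocta-1,7-dien-3-yl]oxy}benzoic acid, via allylic 6-hydroperoxide 11 (not isolated)
Conditions: O2, TPP (cat.), hν, CH2Cl2, 0 °C; then PPh3; secondary alcohol separated from the tertiary regioisomer (about 1:1)
Reagents that add atoms: oxygen, O=O
Why: The Schenck ene reaction of singlet oxygen takes only the trisubstituted alkene (vinyl and arene are inert) and gives the isopropenyl carbinol needed for the Claisen step, whose C6 configuration is irrelevant because it is erased in step 8.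

Step 8
Reactants: 7 (3S,6R)-6-(1,1-dimethoxyethyl)-2,2,6-trimethyloxan-3-ol; 12 4-{[(3R,6RS)-6-hydroxy-3,7-dimethylocta-1,7-dien-3-yl]oxy}benzoic acid
Product: 16 4-hydroxy-3-{(2E,6E)-10-[(2R,5S)-5-hydroxy-2,6,6-trimethyloxan-2-yl]-3,7-dimethyl-10-oxodeca-2,6-dien-1-yl}benzoic acid, via allyl vinyl ether 13 (not isolated), via (6E)-10-oxo aryl linalyl-type ether 14 (not isolated), via ortho-cyclohexadienone 15 (not isolated)
Conditions: 12 (1.5 equiv), 2,4-dinitrophenol (5 mol %), 4 Å MS, xylene, 140 °C, 24–36 h; C2=C3 E/Z about 3:1, Z isomer removed on AgNO3–SiO2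
Reagents that add atoms: none
Why: Ketal exchange and loss of MeOH give the allyl vinyl ether C6–O–C10(=C9H2), whose chair Claisen rearrangement (C5 chain equatorial) forms C8–C9 and the E-C6=C7 bond, and at the same temperature the tertiary aryl allyl ether undergoes the aromatic Claisen rearrangement that forms Ar–C1 and C2=C3 before tautomerising to the phenol; C11 and C14 are spectators, and the trans 14-OH cannot reach C10.

Step 9
Reactants: 16 4-hydroxy-3-{(2E,6E)-10-[(2R,5S)-5-hydroxy-2,6,6-trimethyloxan-2-yl]-3,7-dimethyl-10-oxodeca-2,6-dien-1-yl}benzoic acid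
Product: 17 4-acetoxy-3-{(2E,6E)-10-[(2R,5S)-5-hydroxy-2,6,6-trimethyloxan-2-yl]-3,7-dimethyl-10-oxodeca-2,6-dien-1-yl}benzoic acid
Conditions: 1 M NaOH (2.2 equiv), THF/H2O, 0 °C, Ac2O (1.2 equiv); then 1 M HCl
Reagents that add atoms: acetic anhydride, CC(=O)OC(C)=O
Why: Schotten–Baumann acetylation takes only the phenoxide, because the neopentyl-type 14-OH is inert in water and any mixed anhydride hydrolyses, and the acetate later stops ring bromination and chroman formation.

Step 10
Reactants: 17 4-acetoxy-3-{(2E,6E)-10-[(2R,5S)-5-hydroxy-2,6,6-trimethyloxan-2-yl]-3,7-dimethyl-10-oxodeca-2,6-dien-1-yl}benzoic acid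
Product: 19 (2E,6E,11R,14S)-10-oxo macrolide aryl acetate (nineteen-membered lactone closed on O-14), via MNBA mixed anhydride 18 (not isolated)
Conditions: MNBA (1.5 equiv), DMAP (6 equiv), CH2Cl2, 1 mM, slow addition, rt to 40 °C
Reagents that add atoms: 2-methyl-6-nitrobenzoic anhydride (MNBA), Cc1cccc([N+](=O)[O-])c1C(=O)OC(=O)c1c(C)cccc1[N+](=O)[O-]
Why: In this Shiina macrolactonisation MNBA converts the acid into mixed anhydride 18, whose less hindered acyl group is passed by DMAP to the only free hydroxyl with loss of 2-methyl-6-nitrobenzoate, and C14 is retained because only the acyl–O bond is formed.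

Step 11
Reactants: 19 (2E,6E,11R,14S)-10-oxo macrolide aryl acetate
Product: 20 (2E,6E,10S,11R,14S)-10-hydroxy macrolide aryl acetate
Conditions: Zn(BH4)2, Et2O, −30 to 0 °C; sat. aq NH4Cl
Reagents that add atoms: none
Why: In this Cram-chelate reduction zinc bridges the oxane oxygen and C10=O and hydride enters past the C11 methyl rather than the ring CH2 side to give 10S, while both esters survive this mild reagent.

Step 12
Reactants: 20 (2E,6E,10S,11R,14S)-10-hydroxy macrolide aryl acetate
Product: 21 (2E,6E,10R,11R,14S)-10-bromo macrolide aryl acetate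
Conditions: CBr4, P(n-Oct)3, toluene, 70 °C
Reagents that add atoms: carbon tetrabromide, BrC(Br)(Br)Br
Why: In this Appel-type bromination (Hooz variant for hindered carbinols next to ether carbons) bromide displaces the alkoxyphosphonium group by SN2, inverting 10S-OH to 10R-Br.

Step 13
Reactants: 21 (2E,6E,10R,11R,14S)-10-bromo macrolide aryl acetate
Product: 22 O-acetate of the target (6S,7S,10R,11R,14S)
Conditions: BDSB (Et2SBr·SbCl5Br, 1.05 equiv), MeNO2, −25 °C, 10 min; aq Na2SO3/NaHCO3
Reagents that add atoms: bromodiethylsulfonium bromopentachloroantimonate (BDSB), CC[S+](Br)CC.Cl[Sb-](Cl)(Cl)(Cl)(Cl)Br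
Why: In this bromonium-induced cation–olefin cyclisation, reversible Br+ transfer is productive only at C6=C7, C2 opens that ion anti at C7 through a chair (the E-alkene puts Br and C8 equatorial and CH3 axial, i.e. 6S*,7S*), the C3 cation loses H-2 to give the tetrasubstituted alkene, and the face is chosen by the macrocycle because Br+ arrives from outside while the C8–C11 tether, held by the trans-diequatorial oxane–benzoate clamp, offers C2=C3 to one inner face only, expected to give 6S,7S.

Step 14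
Reactants: 22 O-acetate of the target
Product: 23 target
Conditions: K2CO3 (0.2 equiv), MeOH, 0 °C, 30 min
Reagents that add atoms: none
Why: Zemplén-type methanolysis cleaves the activated aryl acetate far faster than the hindered macrolactone, and the two neopentyl-type secondary bromides are inert to it.

## Compound list
1 | (R)-(−)-linalool | C=C[C@](C)(O)CCC=C(C)C | starting material
2 | (3R)-6,7-epoxy-3,7-dimethyloct-1-en-3-ol (6,7-epoxylinalool) | C=C[C@](C)(O)CCC1OC1(C)C | intermediate
3 | (3RS,6R)-2,2,6-trimethyl-6-vinyloxan-3-ol | C=C[C@@]1(C)CCC(O)C(C)(C)O1 | intermediate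
4 | 1-[(2R,5RS)-5-hydroxy-2,6,6-trimethyloxan-2-yl]ethan-1-one | CC(=O)[C@@]1(C)CCC(O)C(C)(C)O1 | intermediate
5 | (3RS,6R)-6-(1,1-dimethoxyethyl)-2,2,6-trimethyloxan-3-ol | COC(C)(OC)[C@@]1(C)CCC(O)C(C)(C)O1 | intermediate
6 | (6R)-6-(1,1-dimethoxyethyl)-2,2,6-trimethyloxan-3-one | COC(C)(OC)[C@@]1(C)CCC(=O)C(C)(C)O1 | intermediate
7 | (3S,6R)-6-(1,1-dimethoxyethyl)-2,2,6-trimethyloxan-3-ol | COC(C)(OC)[C@@]1(C)CC[C@H](O)C(C)(C)O1 | intermediate
8 | tert-butyl 4-fluorobenzoate | CC(C)(C)OC(=O)c1ccc(F)cc1 | starting material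
9 | tert-butyl 4-{[(3R)-3,7-dimethylocta-1,6-dien-3-yl]oxy}benzoate | C=C[C@](C)(Oc1ccc(cc1)C(=O)OC(C)(C)C)CCC=C(C)C | intermediate
10 | 4-{[(3R)-3,7-dimethylocta-1,6-dien-3-yl]oxy}benzoic acid | C=C[C@](C)(Oc1ccc(cc1)C(=O)O)CCC=C(C)C | intermediate
11 | 4-{[(3R,6RS)-6-hydroperoxy-3,7-dimethylocta-1,7-dien-3-yl]oxy}benzoic acid | C=C[C@](C)(Oc1ccc(cc1)C(=O)O)CCC(OO)C(C)=C | intermediate
12 | 4-{[(3R,6RS)-6-hydroxy-3,7-dimethylocta-1,7-dien-3-yl]oxy}benzoic acid | C=C[C@](C)(Oc1ccc(cc1)C(=O)O)CCC(O)C(C)=C | intermediate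
13 | allyl vinyl ether: 4-{[(3R)-6-({1-[(2R,5S)-5-hydroxy-2,6,6-trimethyloxan-2-yl]ethenyl}oxy)-3,7-dimethylocta-1,7-dien-3-yl]oxy}benzoic acid | C=C[C@](C)(Oc1ccc(cc1)C(=O)O)CCC(OC(=C)[C@@]2(C)CC[C@H](O)C(C)(C)O2)C(C)=C | intermediate
14 | 4-{[(3R,6E)-10-[(2R,5S)-5-hydroxy-2,6,6-trimethyloxan-2-yl]-3,7-dimethyl-10-oxodeca-1,6-dien-3-yl]oxy}benzoic acid | C=C[C@](C)(Oc1ccc(cc1)C(=O)O)CC/C=C(\C)CCC(=O)[C@@]2(C)CC[C@H](O)C(C)(C)O2 | intermediate
15 | ortho-cyclohexadienone tautomer of 16 | O=C1C=CC(C(=O)O)=CC1C/C=C(\C)CC/C=C(\C)CCC(=O)[C@@]2(C)CC[C@H](O)C(C)(C)O2 | intermediate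
16 | 4-hydroxy-3-{(2E,6E)-10-[(2R,5S)-5-hydroxy-2,6,6-trimethyloxan-2-yl]-3,7-dimethyl-10-oxodeca-2,6-dien-1-yl}benzoic acid | OC(=O)c1ccc(O)c(C/C=C(\C)CC/C=C(\C)CCC(=O)[C@@]2(C)CC[C@H](O)C(C)(C)O2)c1 | intermediate
17 | 4-acetoxy-3-{(2E,6E)-10-[(2R,5S)-5-hydroxy-2,6,6-trimethyloxan-2-yl]-3,7-dimethyl-10-oxodeca-2,6-dien-1-yl}benzoic acid | CC(=O)Oc1ccc(cc1C/C=C(\C)CC/C=C(\C)CCC(=O)[C@@]2(C)CC[C@H](O)C(C)(C)O2)C(=O)O | intermediate
18 | MNBA mixed anhydride: the acid of 17 as its 2-methyl-6-nitrobenzoic carboxylic anhydride | CC(=O)Oc1ccc(cc1C/C=C(\C)CC/C=C(\C)CCC(=O)[C@@]2(C)CC[C@H](O)C(C)(C)O2)C(=O)OC(=O)c3c(C)cccc3[N+](=O)[O-] | intermediate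
19 | (2E,6E,11R,14S)-10-oxo 19-membered macrolide, aryl acetate | CC(=O)Oc1ccc2cc1C/C=C(\C)CC/C=C(\C)CCC(=O)[C@@]3(C)CC[C@H](OC2=O)C(C)(C)O3 | intermediate
20 | (2E,6E,10S,11R,14S)-10-hydroxy macrolide, aryl acetate | CC(=O)Oc1ccc2cc1C/C=C(\C)CC/C=C(\C)CC[C@H](O)[C@@]3(C)CC[C@H](OC2=O)C(C)(C)O3 | intermediate
21 | (2E,6E,10R,11R,14S)-10-bromo macrolide, aryl acetate | CC(=O)Oc1ccc2cc1C/C=C(\C)CC/C=C(\C)CC[C@@H](Br)[C@@]3(C)CC[C@H](OC2=O)C(C)(C)O3 | intermediate
22 | O-acetate of the target | CC1=C2Cc3cc(ccc3OC(C)=O)C(=O)O[C@H]3CC[C@@](C)(OC3(C)C)[C@H](Br)CC[C@]2(C)[C@@H](Br)CC1 | intermediate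
23 | target | CC1=C2Cc3cc(ccc3O)C(=O)O[C@H]3CC[C@@](C)(OC3(C)C)[C@H](Br)CC[C@]2(C)[C@@H](Br)CC1 | target

## Step count and risks
Total steps: 14. Longest linear sequence: 12 (steps 1–5, then 8–14).

**Step 13.** The face selectivity at C6=C7 is not proven, and the proton could be lost from the wrong position. The fallback sets out from 21 and comes back at 22. It fixes the C6/C7 configuration before ring closure instead of relying on a free bromonium ion. One equivalent of mCPBA at −20 °C epoxidises the more exposed C6=C7 bond to the (6R,7R)-6,7-epoxy macrolide F1, which can be separated from its diastereomer and assigned. LiBr/AcOH opens it by SN2 at the secondary C6 to the (6S,7R)-6-bromo-7-hydroxy macrolide F2. SnBr4 in CH2Cl2/MeNO2 at −78 °C then ionises the tertiary hydroxyl with anchimeric help from bromine. The configurationally defined bromonium ion is captured transannularly by C2=C3, and loss of H-2 gives 22.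

**Step 12.** The SN2 reaction is next to a fully substituted ether carbon. The ring oxygen may participate, and the step also inherits any wrong-way selectivity from step 11.

**Step 8.** The ketal exchange between two valuable partners is bimolecular, the tertiary aryl ether is acid-sensitive, and E/Z control at C2=C3 is modest. The fallback sets out from 7 and 10 and comes back at 19. The halves are first tied together through the ester, so the Claisen step becomes the ring closure. MNBA/DMAP acylates 7 with 10 to the (3S,6R)-oxanyl 4-(linalyloxy)benzoate F3. Singlet oxygen and then PPh3, as in step 7, give the C6 isopropenyl carbinol ester F4. Heating this at 2 mM in xylene with catalytic 2,4-dinitrophenol makes the ketal exchange intramolecular, and the two [3,3] shifts then deliver the phenolic 10-oxo macrolide F5. Ac2O/pyridine converts it into 19.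

## Further compounds
F1 | step 13 | (6R,7R)-6,7-epoxy macrolide | CC(=O)Oc1ccc2cc1C/C=C(\C)CC[C@H]4O[C@]4(C)CC[C@@H](Br)[C@@]3(C)CC[C@H](OC2=O)C(C)(C)O3
F2 | step 13 | (6S,7R)-6-bromo-7-hydroxy macrolide | CC(=O)Oc1ccc2cc1C/C=C(\C)CC[C@H](Br)[C@](C)(O)CC[C@@H](Br)[C@@]3(C)CC[C@H](OC2=O)C(C)(C)O3
F3 | step 8 | (3S,6R)-oxanyl 4-(linalyloxy)benzoate | C=C[C@](C)(Oc1ccc(cc1)C(=O)O[C@H]2CC[C@@](C)(OC2(C)C)C(C)(OC)OC)CCC=C(C)C
F4 | step 8 | C6 isopropenyl carbinol ester | C=C[C@](C)(Oc1ccc(cc1)C(=O)O[C@H]2CC[C@@](C)(OC2(C)C)C(C)(OC)OC)CCC(O)C(C)=C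
F5 | step 8 | phenolic 10-oxo macrolide | Oc1ccc2cc1C/C=C(\C)CC/C=C(\C)CCC(=O)[C@@]3(C)CC[C@H](OC2=O)C(C)(C)O3
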